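The bicyclo[3.3.1]nonane is numbered C1 (benzoyl bridgehead), C2 (OMe), C3, C4 (C=O), C5 (prenyl bridgehead), C6, C7, C8 (CMe2), C9 (bridging C=O). Everything rests on the C5–C6 disconnection. The precursor is a monocyclic 5-methylidene-dihydropyran in which C6 is an allylic ether carbon held on the C9 enol oxygen. In one flask, zerovalent palladium with a chiral diphosphine ionises C6–O and the C4–C5–C9 diketone enolate recloses through C5 onto C6 (ring B, C5 set), then KOt-Bu closes ring A by Dieckmann condensation. The step exploits the 1,3-dicarbonyl flanking C5 and the allylic C6–C7(=CH2) unit, whose methylene later carries the C7 side chain.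

Key step: step 6

Remark on numbering: C1–C9 are the locants of the target core and are used for the corresponding atoms of every precursor; ring A is C1–C2–C3–C4–C5–C9, ring B is C1–C9–C5–C6–C7–C8.
Assumption: the (1R,2R)-diphosphine is taken to give the (5S) centre of 14; if the sense of induction is the opposite one, its enantiomer is used.

Step 1
Reactants: 1 dimethyl 2-(propan-2-ylidene)propanedioate
Product: 2 2-(propan-2-ylidene)propane-1,3-diol
Conditions: i-Bu2AlH (4.5 equiv), CH2Cl2, −78 to 0 °C; aq. potassium sodium tartrate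
Reagents that add atoms: none
Why: Diisobutylaluminium hydride should reduce both conjugated esters in the 1,2-sense to the allylic diol (ester reduction), conjugate reduction being disfavoured at the fully substituted β-carbon.

Step 2
Reactants: 2 2-(propan-2-ylidene)propane-1,3-diol; 3 methyl (E)-3-methoxybut-2-enoate
Product: 6 methyl 2,4,4-trimethyl-5-methylidene-5,6-dihydro-4H-pyran-3-carboxylate, via allyl enol ether 4 (not isolated), via hydroxy keto ester 5 (not isolated)
Conditions: PPTS (5 mol%), xylenes, 110 to 145 °C, MeOH distilled off, then Dean–Stark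
Reagents that add atoms: none
Why: Acid-catalysed exchange of the methoxy group for one hydroxyl of the diol gives an allyl vinyl ether whose Claisen rearrangement through the tetrasubstituted alkene terminus should build the C1–C8 bond next to the quaternary carbon, and the δ-hydroxy β-keto ester then cyclodehydrates to the conjugated cyclic enol ether; no stereocentre is retained.

Step 3
Reactants: 7 5-methylhex-4-enoic acid
Product: 9 N-methoxy-N,5-dimethylhex-4-enamide, via acyl imidazolide 8 (not isolated)
Conditions: 1,1′-carbonyldiimidazole, CH2Cl2, rt; then MeNH(OMe)·HCl, rt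
Reagents that add atoms: N,O-dimethylhydroxylamine hydrochloride, CNOC.Cl
Why: Activation as the acyl imidazolide and aminolysis (Weinreb amide formation) run under near-neutral conditions that leave the trisubstituted alkene untouched.

Step 4
Reactants: 6 methyl 2,4,4-trimethyl-5-methylidene-5,6-dihydro-4H-pyran-3-carboxylate; 9 N-methoxy-N,5-dimethylhex-4-enamide
Product: 11 methyl 4,4-dimethyl-2-(6-methyl-2-oxohept-5-en-1-yl)-5-methylidene-5,6-dihydro-4H-pyran-3-carboxylate, via lithium dienolate 10 (not isolated)
Conditions: LiN(i-Pr)2 (1.2 equiv), THF, −78 °C; then 9, −78 to −30 °C; aq. NH4Cl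
Reagents that add atoms: none
Why: The ring methyl group (future C5) is the only position that gives a conjugated dienolate of the vinylogous carbonate, since the α-carbon is fully substituted, and the N-methoxy-N-methylamide should acylate it once through a stable chelated tetrahedral intermediate (Weinreb ketone synthesis).

Step 5
Reactants: 11 methyl 4,4-dimethyl-2-(6-methyl-2-oxohept-5-en-1-yl)-5-methylidene-5,6-dihydro-4H-pyran-3-carboxylate
Product: 13 methyl 2-(2,10-dimethyl-6-oxoundeca-2,9-dien-5-yl)-4,4-dimethyl-5-methylidene-5,6-dihydro-4H-pyran-3-carboxylate (racemic), via sodium enolate 12 (not isolated)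
Conditions: NaH (1.05 equiv), THF, 0 °C; prenyl bromide (1.1 equiv), 0 °C to rt
Reagents that add atoms: 1-bromo-3-methylbut-2-ene (prenyl bromide), CC(C)=CCBr
Why: The methylene between the ketone and the enol ether carbon (future C5) is the most acidic site and its extended enolate should be C-alkylated by the primary allylic bromide (enolate alkylation); the new stereocentre forms as a racemate and is erased in step 6.

Step 6
Reactants: 13 methyl 2-(2,10-dimethyl-6-oxoundeca-2,9-dien-5-yl)-4,4-dimethyl-5-methylidene-5,6-dihydro-4H-pyran-3-carboxylate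
Product: 15 (1R,5R)-2-hydroxy-8,8-dimethyl-7-methylidene-3,5-bis(3-methylbut-2-en-1-yl)bicyclo[3.3.1]non-2-ene-4,9-dione (enol form of the trione), via cyclohexanone keto ester 14 (not isolated)
Conditions: Pd2(dba)3·CHCl3 (2.5 mol%), (1R,2R)-N,N′-bis[2-(diphenylphosphanyl)benzoyl]cyclohexane-1,2-diamine (7.5 mol%), t-BuOH (1 equiv), 1,4-dioxane, 60 °C; then KOt-Bu (1.1 equiv), THF, 25 to 60 °C; 1 M HCl
Reagents that add atoms: none
Why: Zerovalent palladium ionises the allylic C6–O bond of 13 to a 2-substituted π-allylpalladium cation paired with the tricarbonyl enolate, t-BuOH shuttles the proton so that the charge sits on the 2-prenyl-1,3-diketone carbon C5, and C5 attacks an allyl terminus to form C5–C6. The closest known reaction types are the palladium-catalysed O-to-C transposition of cyclic allyl enol ethers of β-keto esters and the Tsuji–Trost alkylation of 2-substituted 1,3-diketones. Ring B closes by 6-(enolendo)-exo attack on the allyl terminus, and ring A then closes by Dieckmann condensation (6-(enolendo)-exo-trig) when KOt-Bu lets the C3 enolate of 14 attack the C2 ester. The quaternary C5 stereocentre is set by the chiral diphosphine, which differentiates the enantiotopic faces of the C5 enolate in the contact ion pair, and C1 is set relative to C5 because only the epimer with ester and C5 acyl group cis can cyclise while C1 epimerises freely. Carbon selectivity is secured because O-allylation only regenerates an ionisable allyl enol ether, attack through C1 would need a four-membered ring, the prenyl alkenes do not ionise and C8 has no hydrogen for diene formation. One equivalent of base keeps the unproductive C1 enolate in exchange with the C3 enolate, and the bicyclic β-diketonate with its non-enolisable bridgehead C1 is the thermodynamic sink.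

Step 7
Reactants: 15 (1R,5R)-2-hydroxy-8,8-dimethyl-7-methylidene-3,5-bis(3-methylbut-2-en-1-yl)bicyclo[3.3.1]non-2-ene-4,9-dione
Product: 16 (1R,5R)-2-methoxy-8,8-dimethyl-7-methylidene-3,5-bis(3-methylbut-2-en-1-yl)bicyclo[3.3.1]non-2-ene-4,9-dione
Conditions: Me3SiCHN2 (1.5 equiv), toluene–MeOH (4:1), 0 °C to rt
Reagents that add atoms: (trimethylsilyl)diazomethane, C[Si](C)(C)C=[N+]=[N-]
Why: The acidic enol is O-methylated by the diazoalkane without C-alkylation at C3, and the oxygen on C2 should react preferentially because it lies next to the small equatorial C1 hydrogen whereas the oxygen on C4 is flanked by the C5 prenyl group; the regioisomeric ether would be removed by chromatography.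

Step 8
Reactants: 16 (1R,5R)-2-methoxy-8,8-dimethyl-7-methylidene-3,5-bis(3-methylbut-2-en-1-yl)bicyclo[3.3.1]non-2-ene-4,9-dione
Product: 18 (1R,5S)-1-benzoyl-2-methoxy-8,8-dimethyl-7-methylidene-3,5-bis(3-methylbut-2-en-1-yl)bicyclo[3.3.1]non-2-ene-4,9-dione, via bridgehead lithium species 17 (not isolated)
Conditions: LiN(i-Pr)2 (1.5 equiv), THF, −78 °C; PhCOCl (2 equiv), −78 °C to rt
Reagents that add atoms: benzoyl chloride, O=C(Cl)c1ccccc1
Why: C3 and C5 are fully substituted, so the amide base can only remove the outward-pointing C1 bridgehead hydrogen α to the C9 ketone, and the pyramidal bridgehead carbanion can only be C-acylated, with its configuration fixed by the bicycle (bridgehead lithiation–acylation of bicyclo[3.3.1]nonane-trione enol ethers).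

Step 9
Reactants: 19 prop-2-yn-1-ol
Product: 21 (E)-3-iodo-2-methylprop-2-en-1-ol, via alkenylalane 20 (not isolated)
Conditions: AlMe3 (3 equiv), Cp2ZrCl2 (0.25 equiv), CH2Cl2, 0 °C to rt; then I2, THF, −30 to 0 °C
Reagents that add atoms: trimethylaluminium, C[Al](C)C; iodine, II
Why: Zirconium-catalysed carboalumination (Negishi) adds methyl and aluminium syn across the alkyne with aluminium at the terminus, and iodinolysis with retention should give the (E)-alkenyl iodide.

Step 10
Reactants: 21 (E)-3-iodo-2-methylprop-2-en-1-ol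
Product: 22 (E)-3-iodo-2-methylprop-2-en-1-yl acetate
Conditions: Ac2O, pyridine, DMAP (cat.), CH2Cl2, rt
Reagents that add atoms: acetic anhydride, CC(=O)OC(C)=O
Why: Acylation of the primary allylic alcohol is straightforward and does not affect the alkenyl iodide.

Step 11
Reactants: 18 (1R,5S)-1-benzoyl-2-methoxy-8,8-dimethyl-7-methylidene-3,5-bis(3-methylbut-2-en-1-yl)bicyclo[3.3.1]non-2-ene-4,9-dione; 22 (E)-3-iodo-2-methylprop-2-en-1-yl acetate
Product: 24 (E)-4-[(1R,5S,7S)-1-benzoyl-2-methoxy-8,8-dimethyl-3,5-bis(3-methylbut-2-en-1-yl)-4,9-dioxobicyclo[3.3.1]non-2-en-7-yl]-2-methylbut-2-en-1-yl acetate (target), via alkylborane 23 (not isolated)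
Conditions: 9-BBN (1.3 equiv), THF, 0 °C to rt; then 22, Pd(dppf)Cl2·CH2Cl2 (5 mol%), AsPh3 (10 mol%), Cs2CO3, DMF–H2O, rt
Reagents that add atoms: none
Why: 9-BBN should add to the 1,1-disubstituted exocyclic alkene in preference to the trisubstituted prenyl alkenes and the hindered or vinylogous carbonyl groups, placing boron on the terminal carbon and hydrogen on C7 from the open exo face because ring A blocks the endo face, which sets the side chain endo (7S); B-alkyl Suzuki–Miyaura coupling with the (E)-alkenyl iodide then proceeds with retention of alkene geometry.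

Compound list
1 | dimethyl 2-(propan-2-ylidene)propanedioate | COC(=O)C(=C(C)C)C(=O)OC | starting material
2 | 2-(propan-2-ylidene)propane-1,3-diol | OCC(CO)=C(C)C | intermediate
3 | methyl (E)-3-methoxybut-2-enoate | COC(=O)/C=C(\C)OC | starting material
4 | methyl 3-{[2-(hydroxymethyl)-3-methylbut-2-en-1-yl]oxy}but-2-enoate (allyl enol ether) | COC(=O)C=C(C)OCC(CO)=C(C)C | intermediate
5 | methyl 2-acetyl-4-(hydroxymethyl)-3,3-dimethylpent-4-enoate | COC(=O)C(C(C)=O)C(C)(C)C(=C)CO | intermediate
6 | methyl 2,4,4-trimethyl-5-methylidene-5,6-dihydro-4H-pyran-3-carboxylate | COC(=O)C1=C(C)OCC(=C)C1(C)C | intermediate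
7 | 5-methylhex-4-enoic acid | CC(C)=CCCC(O)=O | starting material
8 | 1-(imidazol-1-yl)-5-methylhex-4-en-1-one (acyl imidazolide) | CC(C)=CCCC(=O)n1ccnc1 | intermediate
9 | N-methoxy-N,5-dimethylhex-4-enamide | CON(C)C(=O)CCC=C(C)C | intermediate
10 | lithium dienolate of 6, drawn as the C-lithiated ring methyl group | [Li]CC1=C(C(=O)OC)C(C)(C)C(=C)CO1 | intermediate
11 | methyl 4,4-dimethyl-2-(6-methyl-2-oxohept-5-en-1-yl)-5-methylidene-5,6-dihydro-4H-pyran-3-carboxylate | COC(=O)C1=C(CC(=O)CCC=C(C)C)OCC(=C)C1(C)C | intermediate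
12 | sodium enolate of 11 | [Na+].[O-]C(CCC=C(C)C)=CC1=C(C(=O)OC)C(C)(C)C(=C)CO1 | intermediate
13 | methyl 2-(2,10-dimethyl-6-oxoundeca-2,9-dien-5-yl)-4,4-dimethyl-5-methylidene-5,6-dihydro-4H-pyran-3-carboxylate (racemic) | COC(=O)C1=C(C(CC=C(C)C)C(=O)CCC=C(C)C)OCC(=C)C1(C)C | intermediate
14 | methyl (5S)-2,2-dimethyl-3-methylidene-5-(5-methylhex-4-enoyl)-5-(3-methylbut-2-en-1-yl)-6-oxocyclohexane-1-carboxylate (both C1 epimers) | COC(=O)C1C(=O)[C@](CC=C(C)C)(C(=O)CCC=C(C)C)CC(=C)C1(C)C | intermediate
15 | (1R,5R)-2-hydroxy-8,8-dimethyl-7-methylidene-3,5-bis(3-methylbut-2-en-1-yl)bicyclo[3.3.1]non-2-ene-4,9-dione | OC1=C(CC=C(C)C)C(=O)[C@]2(CC=C(C)C)CC(=C)C(C)(C)[C@H]1C2=O | intermediate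
16 | (1R,5R)-2-methoxy-8,8-dimethyl-7-methylidene-3,5-bis(3-methylbut-2-en-1-yl)bicyclo[3.3.1]non-2-ene-4,9-dione | COC1=C(CC=C(C)C)C(=O)[C@]2(CC=C(C)C)CC(=C)C(C)(C)[C@H]1C2=O | intermediate
17 | C1-lithiated 16 (bridgehead lithium species) | COC1=C(CC=C(C)C)C(=O)[C@]2(CC=C(C)C)CC(=C)C(C)(C)[C@@]1([Li])C2=O | intermediate
18 | (1R,5S)-1-benzoyl-2-methoxy-8,8-dimethyl-7-methylidene-3,5-bis(3-methylbut-2-en-1-yl)bicyclo[3.3.1]non-2-ene-4,9-dione | COC1=C(CC=C(C)C)C(=O)[C@]2(CC=C(C)C)CC(=C)C(C)(C)[C@@]1(C(=O)c1ccccc1)C2=O | intermediate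
19 | prop-2-yn-1-ol | OCC#C | starting material
20 | dimethyl[(E)-3-(dimethylalumanyloxy)-2-methylprop-1-en-1-yl]alumane (alkenylalane) | C[Al](C)/C=C(\C)CO[Al](C)C | intermediate
21 | (E)-3-iodo-2-methylprop-2-en-1-ol | OC/C(C)=C/I | intermediate
22 | (E)-3-iodo-2-methylprop-2-en-1-yl acetate | CC(=O)OC/C(C)=C/I | intermediate
23 | B-alkyl-9-borabicyclo[3.3.1]nonane from 18, boron on the endo C7 methylene (1R,5S,7S) | COC1=C(CC=C(C)C)C(=O)[C@]2(CC=C(C)C)C[C@H](CB3C4CCCC3CCC4)C(C)(C)[C@@]1(C(=O)c1ccccc1)C2=O | intermediate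
24 | (E)-4-[(1R,5S,7S)-1-benzoyl-2-methoxy-8,8-dimethyl-3,5-bis(3-methylbut-2-en-1-yl)-4,9-dioxobicyclo[3.3.1]non-2-en-7-yl]-2-methylbut-2-en-1-yl acetate | COC1=C(CC=C(C)C)C(=O)[C@]2(CC=C(C)C)C[C@H](C/C=C(\C)COC(C)=O)C(C)(C)[C@@]1(C(=O)c1ccccc1)C2=O | target

Total step count: 11. Longest linear sequence: 8 (steps 1, 2, 4, 5, 6, 7, 8, 11).

Steps most likely to fail

Step 6. The ligand may differentiate the two faces of the C5 enolate only weakly when the ion pair recombines, so the bicycle would form with low enantiomeric purity. Fallback, from 13: the same ring contraction is run without chiral control with Pd(PPh3)4 in DMSO at 80 °C to give the racemic keto ester F1, which KOt-Bu cyclises in the same flask to the racemic trione F2. F2 is resolved by preparative chromatography on a chiral stationary phase (amylose tris(3,5-dimethylphenylcarbamate)); the (1R,5R) enantiomer is 15, where the route is rejoined.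

Step 8. C-acylation of the congested bridgehead carbanion next to the quaternary C8 may be slower than proton return and consumption of the acid chloride by the amide base, leaving 16 unchanged. Fallback, from 16: the lithium species 17 is trapped with the small electrophile I2 to give the bridgehead iodide F3. Iodine–magnesium exchange with i-PrMgCl in THF gives the bridgehead Grignard reagent F4, which adds to benzaldehyde to give the carbinol F5 as two epimers. Oxidation with Dess–Martin periodinane returns to the route at 18.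

Step 11. Hydroboration of the exocyclic alkene, which is shielded by the neighbouring quaternary C8, may be slow enough for hydroboration of the prenyl groups or carbonyl reduction by the dialkylborane to compete, and the allylic acetate may be lost under the basic coupling. Fallback, from 18: iridium-catalysed hydroboration with pinacolborane ([Ir(cod)Cl]2, dppe, CH2Cl2, rt), which is selective for 1,1-disubstituted alkenes and leaves ketones alone, gives the boronate F6. Suzuki–Miyaura coupling of F6 with the iodo alcohol 21 (Pd(OAc)2, SPhos, K3PO4, toluene–H2O, 70 °C) gives the allylic alcohol F7, and acetylation (Ac2O, pyridine) returns to the route at 24.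

Further compounds
F1 | step 6 | racemic methyl 2,2-dimethyl-3-methylidene-5-(5-methylhex-4-enoyl)-5-(3-methylbut-2-en-1-yl)-6-oxocyclohexane-1-carboxylate | COC(=O)C1C(=O)C(CC=C(C)C)(C(=O)CCC=C(C)C)CC(=C)C1(C)C
F2 | step 6 | racemic 2-hydroxy-8,8-dimethyl-7-methylidene-3,5-bis(3-methylbut-2-en-1-yl)bicyclo[3.3.1]non-2-ene-4,9-dione | OC1=C(CC=C(C)C)C(=O)C2(CC=C(C)C)CC(=C)C(C)(C)C1C2=O
F3 | step 8 | 1-iodo-2-methoxy-8,8-dimethyl-7-methylidene-3,5-bis(3-methylbut-2-en-1-yl)bicyclo[3.3.1]non-2-ene-4,9-dione (bridgeheads as in 18) | COC1=C(CC=C(C)C)C(=O)[C@]2(CC=C(C)C)CC(=C)C(C)(C)[C@@]1(I)C2=O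
F4 | step 8 | C1 chloromagnesium derivative of 16 (bridgehead Grignard reagent) | COC1=C(CC=C(C)C)C(=O)[C@]2(CC=C(C)C)CC(=C)C(C)(C)[C@@]1([Mg]Cl)C2=O
F5 | step 8 | 1-[hydroxy(phenyl)methyl]-2-methoxy-8,8-dimethyl-7-methylidene-3,5-bis(3-methylbut-2-en-1-yl)bicyclo[3.3.1]non-2-ene-4,9-dione (bridgeheads as in 18, both carbinol epimers) | COC1=C(CC=C(C)C)C(=O)[C@]2(CC=C(C)C)CC(=C)C(C)(C)[C@@]1(C(O)c1ccccc1)C2=O
F6 | step 11 | (1R,5S,7S)-1-benzoyl-2-methoxy-8,8-dimethyl-3,5-bis(3-methylbut-2-en-1-yl)-7-[(4,4,5,5-tetramethyl-1,3,2-dioxaborolan-2-yl)methyl]bicyclo[3.3.1]non-2-ene-4,9-dione | COC1=C(CC=C(C)C)C(=O)[C@]2(CC=C(C)C)C[C@H](CB3OC(C)(C)C(C)(C)O3)C(C)(C)[C@@]1(C(=O)c1ccccc1)C2=O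
F7 | step 11 | (1R,5S,7S)-1-benzoyl-7-[(E)-4-hydroxy-3-methylbut-2-en-1-yl]-2-methoxy-8,8-dimethyl-3,5-bis(3-methylbut-2-en-1-yl)bicyclo[3.3.1]non-2-ene-4,9-dione | COC1=C(CC=C(C)C)C(=O)[C@]2(CC=C(C)C)C[C@H](C/C=C(\C)CO)C(C)(C)[C@@]1(C(=O)c1ccccc1)C2=O
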